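**Plan**

- Numbering: the upper flavan is rings A (benzo), C (pyran) and B (C2 aryl) with unprimed atoms; the lower flavan is rings D, F and E with primed atoms. Retrosynthesis removes seven benzyl groups, then cuts C3′–O and C4′–O (cis-dihydroxylation of a flav-3-ene), the C2′–ring E bond (arylation of a 2-ethoxy-2H-chromene made from a ring D coumarin), C3–O (from C3–B), and finally O1–C2 and C3–C4 of ring C together.
- Enabling feature: ring C carries ring B at C2, OH at C3 and ring D at C4 all trans. Its O1–C8a–C4a–C4 unit is an ortho-quinone methide of ring A with ring D on the methide carbon C4, and C2–C3 is an E alkene carrying ring B and a boron atom as masked 3-OH.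
- Forward order: the ring A aldehyde and a ring D aryllithium give the benzhydrol; the [4+2] step closes ring C with rings A, B and D in place; the ring D bromide becomes salicylaldehyde, coumarin (ring F) and chromene acetal; ring E is added at C2′; dihydroxylation and hydrogenolysis finish.
- Stereochemistry: C2, C3 and C4 come from the catalyst-controlled endo cycloaddition of the E alkene (C–B to C–O with retention); C2′ comes from catalyst-controlled aryl transfer; C3′ and C4′ come from OsO4 addition anti to the C2′ aryl group.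

Key step: step 6

Remark: in step 6 the enantiomer of the chiral acid that gives 12 is chosen by trial; the sense of induction of the chiral acid catalyst in step 14 is assumed for these substrates, so there the catalyst enantiomer that delivers the drawn configuration is meant; 3,4-bis(benzyloxy)phenylboronic acid is taken as a catalogue compound.

Note on descriptors: the changes C2 S to R (step 7), C2′ S to R (step 15) and C4 S to R (step 16) follow from changed CIP priorities only; no centre is inverted after it is set.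

**Route**

Step 1
Reactants: 1 4,6-dibromoresorcinol
Product: 2 1,5-bis(benzyloxy)-2,4-dibromobenzene
Conditions: BnBr (2.2 equiv), K2CO3, DMF, 60 °C
Reagents that add atoms: benzyl bromide, BrCc1ccccc1
Why: Williamson etherification of both phenols protects ring D oxygens for the organolithium chemistry; no stereocentre is formed.

Step 2
Reactants: 3 2,4-dihydroxybenzaldehyde
Product: 4 4-(benzyloxy)-2-hydroxybenzaldehyde
Conditions: BnBr (1.05 equiv), NaHCO3, MeCN, reflux
Reagents that add atoms: benzyl bromide, BrCc1ccccc1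
Why: Regioselective Williamson alkylation, because the 4-OH is the more acidic, unencumbered phenol whereas the 2-OH is held in a hydrogen bond to the formyl group and is not alkylated by a weak base.

Step 3
Reactants: 2 1,5-bis(benzyloxy)-2,4-dibromobenzene; 4 4-(benzyloxy)-2-hydroxybenzaldehyde
Product: 7 (4-benzyloxy-2-hydroxyphenyl)[2,4-bis(benzyloxy)-5-bromophenyl]methanol (racemic), via aryllithium 5 (not isolated), via sodium phenoxide 6 (not isolated)
Conditions: 2, n-BuLi (1.0 equiv), THF, −78 °C; separately 4, NaH (1.05 equiv), THF, 0 °C; phenoxide added to the aryllithium at −78 °C, then 0 °C; aq. NH4Cl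
Reagents that add atoms: none
Why: Bromine–lithium exchange at one of the two equivalent C–Br bonds (a second exchange on the aryllithium is slow at −78 °C) followed by 1,2-addition of the aryllithium to the formyl group of the pre-formed phenoxide should give the benzhydrol; its carbinol centre is racemic and is erased in step 6.

Step 4
Reactants: 8 3,4-bis(benzyloxy)benzaldehyde
Product: 9 1,2-bis(benzyloxy)-4-ethynylbenzene
Conditions: dimethyl (1-diazo-2-oxopropyl)phosphonate, K2CO3, MeOH/THF, rt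
Reagents that add atoms: dimethyl (1-diazo-2-oxopropyl)phosphonate, CC(=O)C(=[N+]=[N-])P(=O)(OC)OC
Why: Seyferth–Gilbert homologation with the in situ deacylated diazophosphonate converts the aryl aldehyde into the terminal alkyne under mild base that benzyl ethers tolerate.

Step 5
Reactants: 9 1,2-bis(benzyloxy)-4-ethynylbenzene
Product: 10 2-[(E)-2-[3,4-bis(benzyloxy)phenyl]ethenyl]-4,4,5,5-tetramethyl-1,3,2-dioxaborolane
Conditions: pinacolborane (1.2 equiv), Cp2Zr(H)Cl (10 mol %), Et3N (10 mol %), neat, 60 °C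
Reagents that add atoms: pinacolborane, CC1(C)OBOC1(C)C
Why: Cp2Zr(H)Cl-catalysed hydroboration of a terminal alkyne is a syn addition that places boron on the terminal carbon, so only the E alkenyl boronate should form.

Step 6
Reactants: 7 (4-benzyloxy-2-hydroxyphenyl)[2,4-bis(benzyloxy)-5-bromophenyl]methanol; 10 E-styryl pinacol boronate
Product: 12 2-[(2S,3S,4S)-7-(benzyloxy)-2-[3,4-bis(benzyloxy)phenyl]-4-[2,4-bis(benzyloxy)-5-bromophenyl]-3,4-dihydro-2H-chromen-3-yl]-4,4,5,5-tetramethyl-1,3,2-dioxaborolane (2,3-trans-3,4-trans), via ortho-quinone methide 11 (not isolated)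
Conditions: 3,3′-bis(2,4,6-triisopropylphenyl)-1,1′-binaphthalene-2,2′-diyl N-triflylphosphoramide (10 mol %, the enantiomer that gives 2S,3S,4S), 10 (1.5 equiv), toluene, 5 Å MS, 0 °C to rt
Reagents that add atoms: none
Why: Proposed new method: the acid ionises the doubly activated benzhydrol 7 with loss of water to the E ortho-quinone methide 11, which stays hydrogen-bonded and ion-paired to the chiral phosphoramide anion, and the boron-bearing alkene carbon of 10 (nucleophilic because positive charge at the other carbon is stabilised by the para-benzyloxy group of ring B and by σ(C–B) hyperconjugation) bonds to the methide carbon C4 while the ring A oxygen closes on the benzylic carbon C2 in an asynchronous concerted inverse-demand oxa-Diels–Alder reaction. The closest known reaction type is the chiral Brønsted acid-catalysed [4+2] cycloaddition of ortho-quinone methides from 2-hydroxybenzhydrols with styrenes; an alkenyl boronate as the 2π partner is the extrapolation, and the pinacol ester is chosen because it does not exchange ligands and so should not divert the intermediate into boron-to-carbon alkenyl transfer. Ring C is closed by the cycloaddition itself, O1–C2 and C3–C4 forming across the termini of the O1=C8a–C4a=C4 heterodiene. C2 and C3 should come out trans because addition to the E alkene is suprafacial, C4 should come out cis to C2 (hence 3,4-trans) because ring B sits endo over the E-configured methide, and the absolute configuration of all three centres is set by the chiral anion bound at the quinone methide oxygen. The step needs regioselectivity (ring B at C2, boron at C3), which the electron-rich ring B secures and which an oxygen substituent on the alkene would have reversed, and endo selectivity, which the E geometry of 11 with ring D turned away from the carbonyl oxygen favours.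

Step 7
Reactants: 12 chroman-3-yl pinacol boronate
Product: 13 (2R,3S,4S)-7-(benzyloxy)-2-[3,4-bis(benzyloxy)phenyl]-4-[2,4-bis(benzyloxy)-5-bromophenyl]-3,4-dihydro-2H-chromen-3-ol
Conditions: NaBO3·4H2O, THF/H2O (1:1), rt
Reagents that add atoms: sodium perborate, [Na+].[Na+].O[B-]1(O)OO[B-](O)(O)OO1
Why: Oxidation of the C–B bond proceeds by 1,2-migration of C3 from boron to oxygen in the peroxoborate with retention, and the mild buffered perborate should avoid β-elimination of the ring aryloxide.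

Step 8
Reactants: 13 chroman-3-ol
Product: 14 (2R,3S,4S)-3,7-bis(benzyloxy)-2-[3,4-bis(benzyloxy)phenyl]-4-[2,4-bis(benzyloxy)-5-bromophenyl]-3,4-dihydro-2H-chromene
Conditions: NaH, BnBr, n-Bu4NI (cat.), DMF, 0 °C to rt
Reagents that add atoms: benzyl bromide, BrCc1ccccc1
Why: Williamson benzylation of the secondary alkoxide masks the only free hydroxyl against the organolithium, phosphorane and hydride reagents that follow, and the group leaves with the others in step 16.

Step 9
Reactants: 14 hexabenzyl bromide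
Product: 16 2,4-bis(benzyloxy)-5-[(2R,3S,4S)-3,7-bis(benzyloxy)-2-[3,4-bis(benzyloxy)phenyl]-3,4-dihydro-2H-chromen-4-yl]benzaldehyde, via aryllithium 15 (not isolated)
Conditions: n-BuLi (1.1 equiv), THF, −78 °C; DMF, −78 to 0 °C; aq. NH4Cl
Reagents that add atoms: N,N-dimethylformamide, CN(C)C=O
Why: Bromine–lithium exchange is faster at −78 °C than any benzylic deprotonation, and Bouveault formylation of the aryllithium with DMF installs the C4′ carbon ortho to the future O1′.

Step 10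
Reactants: 16 ring D benzaldehyde
Product: 17 4-(benzyloxy)-5-[(2R,3S,4S)-3,7-bis(benzyloxy)-2-[3,4-bis(benzyloxy)phenyl]-3,4-dihydro-2H-chromen-4-yl]-2-hydroxybenzaldehyde
Conditions: MgBr2·OEt2 (3 equiv), toluene/Et2O (10:1), 75 °C; 1 M HCl work-up
Reagents that add atoms: none
Why: Chelation-assisted dealkylation: magnesium held between the formyl oxygen and the ortho ether oxygen activates only that benzyl ether for bromide attack, so the two ring D oxygens are told apart without different protecting groups.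

Step 11
Reactants: 17 ring D salicylaldehyde
Product: 19 7-(benzyloxy)-6-[(2R,3S,4S)-3,7-bis(benzyloxy)-2-[3,4-bis(benzyloxy)phenyl]-3,4-dihydro-2H-chromen-4-yl]-2H-chromen-2-one, via phosphorane ester 18 (not isolated)
Conditions: Ph3P=C=C=O (1.2 equiv), toluene, 110 °C
Reagents that add atoms: (triphenylphosphoranylidene)ketene, O=C=C=P(c1ccccc1)(c1ccccc1)c1ccccc1
Why: The phenol adds to the phosphacumulene to give an ester-stabilised ylide, and its intramolecular Wittig olefination with the ortho formyl group closes the pyranone ring F with the Z alkene enforced by the ring.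

Step 12
Reactants: 19 coumarin
Product: 21 7-(benzyloxy)-6-[(2R,3S,4S)-3,7-bis(benzyloxy)-2-[3,4-bis(benzyloxy)phenyl]-3,4-dihydro-2H-chromen-4-yl]-2-ethoxy-2H-chromene (both C2′ epimers), via lactol 20 (not isolated)
Conditions: i-Bu2AlH (1.1 equiv), CH2Cl2, −78 °C; aq. potassium sodium tartrate; crude lactol, EtOH, PPTS (cat.), rt
Reagents that add atoms: ethanol, CCO
Why: Partial reduction of the lactone stops at the aluminium hemiacetal at −78 °C, and acid-catalysed acetalisation through the benzopyrylium ion gives the ethyl acetal; the acetal centre is uncontrolled and is erased in step 14.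

Step 13
Reactants: 22 3,4-bis(benzyloxy)phenylboronic acid
Product: 23 diethyl 3,4-bis(benzyloxy)phenylboronate
Conditions: EtOH, toluene, azeotropic removal of water over 4 Å MS; concentrated and used crude
Reagents that add atoms: ethanol, CCO
Why: Boronic acid esterification by removal of water gives the labile diethyl ester, which can exchange its alkoxy groups with the chiral diol-acid catalyst of step 14.

Step 14
Reactants: 21 2-ethoxy-2H-chromene; 23 diethyl 3,4-bis(benzyloxy)phenylboronate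
Product: 24 (2S)-7-(benzyloxy)-2-[3,4-bis(benzyloxy)phenyl]-6-[(2R,3S,4S)-3,7-bis(benzyloxy)-2-[3,4-bis(benzyloxy)phenyl]-3,4-dihydro-2H-chromen-4-yl]-2H-chromene
Conditions: (2S,3S)-4-(dibenzylamino)-2,3-dihydroxy-4-oxobutanoic acid (10 mol %), Yb(OTf)3 (9 mol %), 23 (1.5 equiv), EtOAc, −20 to 4 °C
Reagents that add atoms: none
Why: Petasis-type boronate addition to a chromene acetal: the acid pair ionises the acetal to the 7-alkoxybenzopyrylium ion and the aryl group is transferred to C2′ from the boronate bound to the chiral tartaric acid amide, so C2′ is set by the catalyst while the remote upper unit exerts no control.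

Step 15
Reactants: 24 flav-3-ene
Product: 25 (2R,3S,4S)-7-(benzyloxy)-2-[3,4-bis(benzyloxy)phenyl]-6-[(2R,3S,4S)-3,7-bis(benzyloxy)-2-[3,4-bis(benzyloxy)phenyl]-3,4-dihydro-2H-chromen-4-yl]-3,4-dihydro-2H-chromene-3,4-diol
Conditions: OsO4 (5 mol %), NMO (1.5 equiv), acetone/H2O (9:1), rt
Reagents that add atoms: osmium tetroxide, O=[Os](=O)(=O)=O; N-methylmorpholine N-oxide, C[N+]1([O-])CCOCC1; water, O
Why: Catalytic osmium tetroxide syn-dihydroxylation of the only alkene should occur on the face away from the C2′ aryl group, which gives the 2′,3′-trans-3′,4′-cis diol.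

Step 16
Reactants: 25 heptabenzyl diol
Product: 26 (2R,3S,4S)-2-(3,4-dihydroxyphenyl)-6-[(2R,3S,4R)-2-(3,4-dihydroxyphenyl)-3,7-dihydroxy-3,4-dihydro-2H-chromen-4-yl]-3,4-dihydro-2H-chromene-3,4,7-triol (CNP0280090.4)
Conditions: H2 (1 atm), Pd(OH)2/C, THF/MeOH (1:1), rt, neutral, stopped at full debenzylation
Reagents that add atoms: none
Why: Hydrogenolysis of the six aryl benzyl ethers and the C3 benzyl ether under neutral conditions should be faster than cleavage of the ring C–O bonds or the C4′ hydroxyl, and no stereocentre is touched.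

**Compound list**

1 | 4,6-dibromoresorcinol | Oc1cc(O)c(Br)cc1Br | starting material
2 | 1,5-bis(benzyloxy)-2,4-dibromobenzene | Brc1cc(Br)c(OCc2ccccc2)cc1OCc1ccccc1 | intermediate
3 | 2,4-dihydroxybenzaldehyde | O=Cc1ccc(O)cc1O | starting material
4 | 4-(benzyloxy)-2-hydroxybenzaldehyde | O=Cc1ccc(OCc2ccccc2)cc1O | intermediate
5 | [2,4-bis(benzyloxy)-5-bromophenyl]lithium (formed in situ) | [Li]c1cc(Br)c(OCc2ccccc2)cc1OCc1ccccc1 | intermediate
6 | sodium 5-(benzyloxy)-2-formylphenolate (formed in situ) | [Na+].[O-]c1cc(OCc2ccccc2)ccc1C=O | intermediate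
7 | (4-benzyloxy-2-hydroxyphenyl)[2,4-bis(benzyloxy)-5-bromophenyl]methanol, racemic | OC(c1ccc(OCc2ccccc2)cc1O)c1cc(Br)c(OCc2ccccc2)cc1OCc1ccccc1 | intermediate
8 | 3,4-bis(benzyloxy)benzaldehyde | O=Cc1ccc(OCc2ccccc2)c(OCc2ccccc2)c1 | starting material
9 | 1,2-bis(benzyloxy)-4-ethynylbenzene | C#Cc1ccc(OCc2ccccc2)c(OCc2ccccc2)c1 | intermediate
10 | 2-[(E)-2-[3,4-bis(benzyloxy)phenyl]ethenyl]-4,4,5,5-tetramethyl-1,3,2-dioxaborolane | CC1(C)OB(/C=C/c2ccc(OCc3ccccc3)c(OCc3ccccc3)c2)OC1(C)C | intermediate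
11 | (6E)-3-(benzyloxy)-6-{[2,4-bis(benzyloxy)-5-bromophenyl]methylidene}cyclohexa-2,4-dien-1-one (formed in situ) | O=C1C=C(OCc2ccccc2)C=C/C1=C\c1cc(Br)c(OCc2ccccc2)cc1OCc1ccccc1 | intermediate
12 | 2-[(2S,3S,4S)-7-(benzyloxy)-2-[3,4-bis(benzyloxy)phenyl]-4-[2,4-bis(benzyloxy)-5-bromophenyl]-3,4-dihydro-2H-chromen-3-yl]-4,4,5,5-tetramethyl-1,3,2-dioxaborolane, 2,3-trans-3,4-trans | c1ccccc1COc1ccc2c(c1)O[C@H](c1ccc(OCc3ccccc3)c(OCc3ccccc3)c1)[C@@H](B3OC(C)(C)C(C)(C)O3)[C@@H]2c1cc(Br)c(OCc3ccccc3)cc1OCc1ccccc1 | intermediate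
13 | (2R,3S,4S)-7-(benzyloxy)-2-[3,4-bis(benzyloxy)phenyl]-4-[2,4-bis(benzyloxy)-5-bromophenyl]-3,4-dihydro-2H-chromen-3-ol | c1ccccc1COc1ccc2c(c1)O[C@H](c1ccc(OCc3ccccc3)c(OCc3ccccc3)c1)[C@@H](O)[C@@H]2c1cc(Br)c(OCc3ccccc3)cc1OCc1ccccc1 | intermediate
14 | (2R,3S,4S)-3,7-bis(benzyloxy)-2-[3,4-bis(benzyloxy)phenyl]-4-[2,4-bis(benzyloxy)-5-bromophenyl]-3,4-dihydro-2H-chromene | c1ccccc1COc1ccc2c(c1)O[C@H](c1ccc(OCc3ccccc3)c(OCc3ccccc3)c1)[C@@H](OCc1ccccc1)[C@@H]2c1cc(Br)c(OCc3ccccc3)cc1OCc1ccccc1 | intermediate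
15 | aryllithium from 14, lithium in place of bromine (formed in situ) | c1ccccc1COc1ccc2c(c1)O[C@H](c1ccc(OCc3ccccc3)c(OCc3ccccc3)c1)[C@@H](OCc1ccccc1)[C@@H]2c1cc([Li])c(OCc3ccccc3)cc1OCc1ccccc1 | intermediate
16 | 2,4-bis(benzyloxy)-5-[(2R,3S,4S)-3,7-bis(benzyloxy)-2-[3,4-bis(benzyloxy)phenyl]-3,4-dihydro-2H-chromen-4-yl]benzaldehyde | c1ccccc1COc1ccc2c(c1)O[C@H](c1ccc(OCc3ccccc3)c(OCc3ccccc3)c1)[C@@H](OCc1ccccc1)[C@@H]2c1cc(C=O)c(OCc3ccccc3)cc1OCc1ccccc1 | intermediate
17 | 4-(benzyloxy)-5-[(2R,3S,4S)-3,7-bis(benzyloxy)-2-[3,4-bis(benzyloxy)phenyl]-3,4-dihydro-2H-chromen-4-yl]-2-hydroxybenzaldehyde | c1ccccc1COc1ccc2c(c1)O[C@H](c1ccc(OCc3ccccc3)c(OCc3ccccc3)c1)[C@@H](OCc1ccccc1)[C@@H]2c1cc(C=O)c(O)cc1OCc1ccccc1 | intermediate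
18 | 5-(benzyloxy)-4-[(2R,3S,4S)-3,7-bis(benzyloxy)-2-[3,4-bis(benzyloxy)phenyl]-3,4-dihydro-2H-chromen-4-yl]-2-formylphenyl (triphenylphosphoranylidene)acetate (formed in situ) | c1ccccc1COc1ccc2c(c1)O[C@H](c1ccc(OCc3ccccc3)c(OCc3ccccc3)c1)[C@@H](OCc1ccccc1)[C@@H]2c1cc(C=O)c(OC(=O)C=P(c3ccccc3)(c3ccccc3)c3ccccc3)cc1OCc1ccccc1 | intermediate
19 | 7-(benzyloxy)-6-[(2R,3S,4S)-3,7-bis(benzyloxy)-2-[3,4-bis(benzyloxy)phenyl]-3,4-dihydro-2H-chromen-4-yl]-2H-chromen-2-one | c1ccccc1COc1ccc2c(c1)O[C@H](c1ccc(OCc3ccccc3)c(OCc3ccccc3)c1)[C@@H](OCc1ccccc1)[C@@H]2c1cc2c(cc1OCc3ccccc3)OC(=O)C=C2 | intermediate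
20 | 7-(benzyloxy)-6-[(2R,3S,4S)-3,7-bis(benzyloxy)-2-[3,4-bis(benzyloxy)phenyl]-3,4-dihydro-2H-chromen-4-yl]-2H-chromen-2-ol, both C2′ epimers (formed in situ) | c1ccccc1COc1ccc2c(c1)O[C@H](c1ccc(OCc3ccccc3)c(OCc3ccccc3)c1)[C@@H](OCc1ccccc1)[C@@H]2c1cc2c(cc1OCc3ccccc3)OC(O)C=C2 | intermediate
21 | 7-(benzyloxy)-6-[(2R,3S,4S)-3,7-bis(benzyloxy)-2-[3,4-bis(benzyloxy)phenyl]-3,4-dihydro-2H-chromen-4-yl]-2-ethoxy-2H-chromene, both C2′ epimers | c1ccccc1COc1ccc2c(c1)O[C@H](c1ccc(OCc3ccccc3)c(OCc3ccccc3)c1)[C@@H](OCc1ccccc1)[C@@H]2c1cc2c(cc1OCc3ccccc3)OC(OCC)C=C2 | intermediate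
22 | 3,4-bis(benzyloxy)phenylboronic acid | OB(O)c1ccc(OCc2ccccc2)c(OCc2ccccc2)c1 | starting material
23 | diethyl 3,4-bis(benzyloxy)phenylboronate | CCOB(OCC)c1ccc(OCc2ccccc2)c(OCc2ccccc2)c1 | intermediate
24 | (2S)-7-(benzyloxy)-2-[3,4-bis(benzyloxy)phenyl]-6-[(2R,3S,4S)-3,7-bis(benzyloxy)-2-[3,4-bis(benzyloxy)phenyl]-3,4-dihydro-2H-chromen-4-yl]-2H-chromene | c1ccccc1COc1ccc2c(c1)O[C@H](c1ccc(OCc3ccccc3)c(OCc3ccccc3)c1)[C@@H](OCc1ccccc1)[C@@H]2c1cc2c(cc1OCc3ccccc3)O[C@H](c1ccc(OCc3ccccc3)c(OCc3ccccc3)c1)C=C2 | intermediate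
25 | (2R,3S,4S)-7-(benzyloxy)-2-[3,4-bis(benzyloxy)phenyl]-6-[(2R,3S,4S)-3,7-bis(benzyloxy)-2-[3,4-bis(benzyloxy)phenyl]-3,4-dihydro-2H-chromen-4-yl]-3,4-dihydro-2H-chromene-3,4-diol | c1ccccc1COc1ccc2c(c1)O[C@H](c1ccc(OCc3ccccc3)c(OCc3ccccc3)c1)[C@@H](OCc1ccccc1)[C@@H]2c1cc2c(cc1OCc3ccccc3)O[C@H](c1ccc(OCc3ccccc3)c(OCc3ccccc3)c1)[C@@H](O)[C@H]2O | intermediate
26 | (2R,3S,4S)-2-(3,4-dihydroxyphenyl)-6-[(2R,3S,4R)-2-(3,4-dihydroxyphenyl)-3,7-dihydroxy-3,4-dihydro-2H-chromen-4-yl]-3,4-dihydro-2H-chromene-3,4,7-triol | Oc1ccc2c(c1)O[C@H](c1ccc(O)c(O)c1)[C@@H](O)[C@@H]2c1cc2c(cc1O)O[C@H](c1ccc(O)c(O)c1)[C@@H](O)[C@H]2O | target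

**Step count**

Total: 16 steps. Longest linear sequence: 12 steps (1, 3, 6 to 12, 14 to 16).

**Steps most likely to fail**

Step 6. The boron-substituted alkene may be too weak a 2π donor for the strongly stabilised quinone methide, the open intermediate may lose boron by alkenyl transfer instead of closing at oxygen, or facial control by the acid anion may be poor. The fallback uses known reactions and builds ring C in two stages, setting out from 7 and 10 and returning at 13.
- The pinacol ester of 10 is cleaved (NaIO4, NH4OAc, acetone/H2O) to (E)-2-[3,4-bis(benzyloxy)phenyl]ethenylboronic acid F1, which is esterified with ethanol to its diethyl ester F2.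
- With 3,3′-dibromo-BINOL as catalyst, F2 transfers its alkenyl group to the methide carbon of 11 released from 7. This biphenol-catalysed conjugate alkenylation of ortho-quinone methides sets C4 and gives 5-(benzyloxy)-2-[(2E)-1-[2,4-bis(benzyloxy)-5-bromophenyl]-3-[3,4-bis(benzyloxy)phenyl]prop-2-en-1-yl]phenol F3, configured at C1 of the chain as C4 of 13.
- Silylation (TBSCl, imidazole) gives the tert-butyldimethylsilyl ether F4.
- Shi epoxidation (fructose-derived ketone, KHSO5) gives the trans-epoxide F5 under reagent control.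
- Fluoride followed by camphorsulfonic acid lets the freed phenol open the epoxide 6-endo at the benzylic carbon with inversion, which should deliver 13 with the 2,3-trans-3,4-trans pattern.

Step 14. Aryl transfer from boron may be sluggish, and an uncatalysed background addition to the very stable benzopyrylium ion may erode facial selectivity at C2′. The fallback sets out from bromide 14 and returns at 24 through a flavanone.
- Bromine–lithium exchange and acylation with N-methoxy-N-methylacetamide give the methyl ketone F6.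
- MgBr2·OEt2 removes the benzyl group ortho to the acetyl group to give the 2-hydroxyacetophenone F7.
- N,N-dimethylformamide dimethyl acetal gives the enaminone F8, and acid closes it to the chromone F9.
- Conjugate addition of boronic acid 22 with Pd(OCOCF3)2 and a chiral 2-(pyridin-2-yl)oxazoline ligand, a known asymmetric arylation of chromones, gives the (2′S)-flavanone F10.
- NaBH4 gives the 2′,4′-cis-flavan-4′-ol F11, and acid-catalysed dehydration (TsOH, toluene) returns 24.

Step 16. Hydrogenolysis may over-reduce the para-oxygen-activated benzylic C4′–O bond while the hindered C3 benzyl ether is still being cleaved. The fallback masks the diol first, setting out from 25 and returning at 26.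
- TESOTf and 2,6-lutidine give the 3′,4′-bis(triethylsilyl) ether F12, in which C4′ no longer carries a free benzylic hydroxyl.
- Hydrogenolysis (H2, Pd(OH)2/C, EtOAc) gives the debenzylated bis(triethylsilyl) ether F13.
- HF·pyridine in THF removes the silyl groups under nearly neutral conditions to give 26.

**Further compounds**

F1 | step 6 | (E)-2-[3,4-bis(benzyloxy)phenyl]ethenylboronic acid | OB(O)/C=C/c1ccc(OCc2ccccc2)c(OCc2ccccc2)c1
F2 | step 6 | diethyl (E)-2-[3,4-bis(benzyloxy)phenyl]ethenylboronate | CCOB(OCC)/C=C/c1ccc(OCc2ccccc2)c(OCc2ccccc2)c1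
F3 | step 6 | 5-(benzyloxy)-2-[(2E)-1-[2,4-bis(benzyloxy)-5-bromophenyl]-3-[3,4-bis(benzyloxy)phenyl]prop-2-en-1-yl]phenol, C1 configured as C4 of 13 | Oc1cc(OCc2ccccc2)ccc1[C@H](/C=C/c1ccc(OCc2ccccc2)c(OCc2ccccc2)c1)c1cc(Br)c(OCc2ccccc2)cc1OCc1ccccc1
F4 | step 6 | tert-butyldimethylsilyl ether of F3 | CC(C)(C)[Si](C)(C)Oc1cc(OCc2ccccc2)ccc1[C@H](/C=C/c1ccc(OCc2ccccc2)c(OCc2ccccc2)c1)c1cc(Br)c(OCc2ccccc2)cc1OCc1ccccc1
F5 | step 6 | trans-epoxide of F4, 3-[3,4-bis(benzyloxy)phenyl]oxiran-2-yl in place of the styryl group | CC(C)(C)[Si](C)(C)Oc1cc(OCc2ccccc2)ccc1[C@H]([C@@H]1O[C@H]1c1ccc(OCc2ccccc2)c(OCc2ccccc2)c1)c1cc(Br)c(OCc2ccccc2)cc1OCc1ccccc1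
F6 | step 14 | 1-{2,4-bis(benzyloxy)-5-[(2R,3S,4S)-3,7-bis(benzyloxy)-2-[3,4-bis(benzyloxy)phenyl]-3,4-dihydro-2H-chromen-4-yl]phenyl}ethanone | c1ccccc1COc1ccc2c(c1)O[C@H](c1ccc(OCc3ccccc3)c(OCc3ccccc3)c1)[C@@H](OCc1ccccc1)[C@@H]2c1cc(C(C)=O)c(OCc3ccccc3)cc1OCc1ccccc1
F7 | step 14 | 1-{4-(benzyloxy)-5-[(2R,3S,4S)-3,7-bis(benzyloxy)-2-[3,4-bis(benzyloxy)phenyl]-3,4-dihydro-2H-chromen-4-yl]-2-hydroxyphenyl}ethanone | c1ccccc1COc1ccc2c(c1)O[C@H](c1ccc(OCc3ccccc3)c(OCc3ccccc3)c1)[C@@H](OCc1ccccc1)[C@@H]2c1cc(C(C)=O)c(O)cc1OCc1ccccc1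
F8 | step 14 | (2E)-3-(dimethylamino)-1-{4-(benzyloxy)-5-[(2R,3S,4S)-3,7-bis(benzyloxy)-2-[3,4-bis(benzyloxy)phenyl]-3,4-dihydro-2H-chromen-4-yl]-2-hydroxyphenyl}prop-2-en-1-one | c1ccccc1COc1ccc2c(c1)O[C@H](c1ccc(OCc3ccccc3)c(OCc3ccccc3)c1)[C@@H](OCc1ccccc1)[C@@H]2c1cc(C(=O)/C=C/N(C)C)c(O)cc1OCc1ccccc1
F9 | step 14 | 7-(benzyloxy)-6-[(2R,3S,4S)-3,7-bis(benzyloxy)-2-[3,4-bis(benzyloxy)phenyl]-3,4-dihydro-2H-chromen-4-yl]-4H-chromen-4-one | c1ccccc1COc1ccc2c(c1)O[C@H](c1ccc(OCc3ccccc3)c(OCc3ccccc3)c1)[C@@H](OCc1ccccc1)[C@@H]2c1cc2c(cc1OCc3ccccc3)OC=CC2=O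
F10 | step 14 | (2S)-7-(benzyloxy)-2-[3,4-bis(benzyloxy)phenyl]-6-[(2R,3S,4S)-3,7-bis(benzyloxy)-2-[3,4-bis(benzyloxy)phenyl]-3,4-dihydro-2H-chromen-4-yl]-2,3-dihydro-4H-chromen-4-one | c1ccccc1COc1ccc2c(c1)O[C@H](c1ccc(OCc3ccccc3)c(OCc3ccccc3)c1)[C@@H](OCc1ccccc1)[C@@H]2c1cc2c(cc1OCc3ccccc3)O[C@H](c1ccc(OCc3ccccc3)c(OCc3ccccc3)c1)CC2=O
F11 | step 14 | (2S,4S)-7-(benzyloxy)-2-[3,4-bis(benzyloxy)phenyl]-6-[(2R,3S,4S)-3,7-bis(benzyloxy)-2-[3,4-bis(benzyloxy)phenyl]-3,4-dihydro-2H-chromen-4-yl]-3,4-dihydro-2H-chromen-4-ol, 2,4-cis | c1ccccc1COc1ccc2c(c1)O[C@H](c1ccc(OCc3ccccc3)c(OCc3ccccc3)c1)[C@@H](OCc1ccccc1)[C@@H]2c1cc2c(cc1OCc3ccccc3)O[C@H](c1ccc(OCc3ccccc3)c(OCc3ccccc3)c1)C[C@@H]2O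
F12 | step 16 | 3′,4′-bis(triethylsilyl) ether of 25 | c1ccccc1COc1ccc2c(c1)O[C@H](c1ccc(OCc3ccccc3)c(OCc3ccccc3)c1)[C@@H](OCc1ccccc1)[C@@H]2c1cc2c(cc1OCc3ccccc3)O[C@H](c1ccc(OCc3ccccc3)c(OCc3ccccc3)c1)[C@@H](O[Si](CC)(CC)CC)[C@H]2O[Si](CC)(CC)CC
F13 | step 16 | 3′,4′-bis(triethylsilyl) ether of 26 | Oc1ccc2c(c1)O[C@H](c1ccc(O)c(O)c1)[C@@H](O)[C@@H]2c1cc2c(cc1O)O[C@H](c1ccc(O)c(O)c1)[C@@H](O[Si](CC)(CC)CC)[C@H]2O[Si](CC)(CC)CC
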